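# Proposed total synthesis of (S)-salazinic acid by silicon-tethered triyne cyclotrimerisation

## Analysis of the target

The target is salazinic acid as its (S)-lactol. It is a depsidone: ring A and ring B are benzene rings joined by an ester and by an ether, which makes the seven-membered ring C (a dibenzo[b,e][1,4]dioxepin-11-one), and ring D is a five-membered lactol-lactone (a 3-hydroxyphthalide) fused to ring B. In what follows the ring A carbons are called a1 (bears the ester carbonyl), a2 (ether oxygen), a3 (formyl), a4 (hydroxyl), a5 (hydrogen) and a6 (methyl), and the ring B carbons b1 (ester oxygen), b2 (hydroxymethyl), b3 (hydroxyl), b4 (lactone carbonyl), b5 (lactol carbon) and b6 (ether oxygen). The only stereocentre is the lactol carbon on b5; it is a hemiacetal that opens reversibly to the achiral formyl acid, so it has no second centre to relate to, it epimerises in solution, and the (S) form can be secured only as a solid. Sensitive groups are the aryl ester of ring C (open to hydroxide and peroxide), the salicylaldehyde on ring A, the b2 benzylic alcohol between two oxygens (quinone methide chemistry in strong acid) and the lactol itself. The difficulty is substitution density: ring B carries six different substituents, ring A five, and both bridges join carbons that are flanked on two sides, where diaryl ether formation and lactonisation are slow. The strategy rests on reading ring A as three two-carbon units, a6–a1, a2–a3 and a4–a5, of which the first hangs through its carbonyl from the b1 oxygen and the second directly from the b6 oxygen; ring A can therefore be assembled from three alkynes tied to a ring B catechol, and ring C arises in the same event.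

## Retrosynthetic reasoning

**32 back to 31.** No bond is cut. Because the lactol carbon racemises through ring opening, no reagent-controlled step can fix it permanently; the racemate 31 is the real synthetic goal and the (S) form 32 is drawn from it by a seeded, crystallisation-driven deracemisation in which racemisation in solution feeds the growing crystals.

**31 back to 29 (through 30).** Ring D is opened at the bond between the lactol carbon and the ring oxygen, and b2/b3 are re-protected. The b5 aldehyde is carried as a dimethyl acetal and the b4 acid as a methyl ester, b2 hydroxymethyl and b3 hydroxyl together as one isopropylidene ketal. Saponification is ruled out because ring C is an aryl ester; the forward step instead frees the aldehyde with acid and lets its hydrate anion cleave the neighbouring methyl ester intramolecularly at pH 8, a much faster process than attack on the hindered ring C ester.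

**29 back to 28 and 27.** The a3 formyl group is taken back to a hydroxymethyl group (29 from 28), and the a4 hydroxyl together with that hydroxymethyl group to a cyclic aryl–silicon–oxygen unit (28 from 27). Cutting the a4–O bond in favour of a4–Si means the phenol oxygen never has to be introduced onto a finished arene, and the order matters: the peroxide oxidation is run while a3 is still an alcohol, so no Dakin reaction can occur, and the b2 alcohol stays masked by the ketal so that the later benzylic oxidation touches a3 only.

**27 back to 26 (key disconnection).** Bonds a1–a2, a3–a4 and a5–a6 are cut, which dissolves ring A, ring C and the oxasilole at once into the triyne 26: a but-2-ynoate on the b1 oxygen, an ynol ether on the b6 oxygen, and an ethynylsilane tied to the ynol ether through a CH2–O–Si link. These cuts were chosen over a diaryl ether or lactone disconnection because every bond to ring B in 26 is a simple O-acylation or O-alkynylation of a phenol, and the tethers decide where methyl, silicon and the oxygenated methylene end up on ring A. The forward reaction has to favour the intramolecular cycloaddition over oligomerisation and has to close a seven-membered ring through an aryl ester.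

**26 back to 22 and 25, 22 back to 18 and 19.** The labile Si–O bond is cut last in the forward sense (26 from alcohol 22 and chlorosilane 25, itself from 23 and 24), so that it meets only the cyclotrimerisation. The ester C–O bond is cut next (21 from phenol 18 and but-2-ynoic acid 19, activated as anhydride 20). The ester must follow the ynol ether because it would not survive the basic conditions that make the ynol ether.

**18 back to 17, 17 back to 13 and 15.** The b1 oxygen is revealed from an allyl ether, the one group that can be removed under neutral conditions next to an acid-sensitive ynol ether and that cannot migrate to the neighbouring phenoxide. The ynol ether C–O bond is cut to phenol 13 and the dibromoalkene 15 (from aldehyde 14); copper-catalysed vinylation followed by dehydrobromination makes it without organolithium reagents.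

**13 back to 9.** The b6 oxygen is traced to a formyl group (13 from 11 by aryl migration to oxygen), and that formyl group to a phenoxide-directed formylation of 9, in which only one ortho position is open. The b1 hydroxyl must be free for this formylation and allylated afterwards (10 to 11), which is why an earlier, temporary benzyl group is used on the same oxygen.

**9 back to 5.** The b2 carbon is cut off as a formyl group introduced ortho to the only free phenol of 5 (giving 6), reduced (7) and tied to the b3 oxygen as the ketal (8). With the b1 oxygen benzylated, ketal formation has only one regiochemical outcome; hydrogenolysis then frees the b1 hydroxyl (9).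

**5 back to 1.** The b5 aldehyde comes from the aryl methyl group of methyl orsellinate 1: acetylation (2), radical dibromination at the only benzylic position (3) and methanolysis (4) are done first, while the ring carries nothing else that a bromine atom could attack. Selective benzylation of the phenol para to the ester gives 5.

## Alternatives that were turned down

Capital labels A1 to A8 are compounds of the alternatives; small labels a1 to a6 and b1 to b6 remain ring positions.

**Alternative 1: Ring B built by Michael–Claisen benzannulation on the ether oxygen.** Ring B is cut at b4–b5 and b1–b2. In the forward direction methyl acetoacetate A1 adds through its central carbon to the alkoxy-bearing carbon of the aryloxy acrylate A2, which already carries ring A on its a2 oxygen, and expels methoxide. Its methyl ketone then condenses onto the acrylate ester and the ring aromatises to the resorcinol A3.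
- For: ring B is made in one step from acyclic material, no precious metal is needed, and the diaryl ether bond is never formed at a crowded arene. The chosen route shares the last advantage, but its ring B costs eleven steps.
- Against: A3 has hydrogen at b2 and at a3 and has no ring C. Two one-carbon units must still be put onto an electron-rich diaryl ether, where b2, a3 and a5 compete. The two resorcinol hydroxyls must be told apart, the tert-butyl ester must be cleaved with acid in the presence of an acetal, and the lactone must then be closed between two hindered partners.
- Comparison: the step economy gained in ring B is spent after the key step, in operations whose regiochemistry is not fixed. The chosen route delivers ring A with all five substituents placed by the tethers and closes ring C in the same step.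

**Alternative 2: Ring D by ozonolytic contraction of an isocoumarin.** Only ring D is disconnected: the lactol is traced to the enol-lactone alkene of the isocoumarin-fused depsidone A4. Ozonolysis cleaves that alkene, one carbon leaves as formate, and the b4 acid closes onto the new b5 aldehyde to give the protected lactol A5.
- For: the aldehyde and the acid are unveiled together and no ester has to be cleaved next to ring C. On this point it is stronger than the two-stage acid and bicarbonate endgame chosen here.
- Against: it is an endgame device. The whole depsidone with its two crowded rings must already exist in A4, and ring B must in addition carry a two-carbon unit at b5. The oxidant meets electron-rich aryl ethers and a free aromatic aldehyde. The lactol still equilibrates, so nothing is gained for the stereocentre.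
- Comparison: the chosen strategy solves the core problem (rings A and C) and pays for ring D with one extra protecting group, the acetal, which is installed in step 3 at no cost in steps.

**Alternative 3: Ring A from dehydroacetic acid by pyranone-to-arene ring transformation.** Ring C is cut at the carbonyl–oxygen bond to b1 and ring A at a5–a6. Dehydroacetic acid A6 is first joined through its 4-oxygen to b6, giving the aryloxypyranone A7. A carbonate base then makes the b1 phenoxide open the pyranone lactone, which forms the ring C ester, and the freed methyl ketone condenses with the acetyl group to aromatise ring A, giving A8.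
- For: ring A comes from a very cheap building block, rings A and C form in one metal-free cascade at ordinary concentration, and no labile silyl ether is involved. In the cost and number of steps to ring A it is stronger than the chosen route.
- Against: A8 lacks the a3 formyl group and has two free positions ortho to the a4 hydroxyl. A late ortho-formylation would have to choose a3, which is flanked by the hydroxyl and the aryloxy bridge, over the open a5, and nothing in A8 enforces that. Forming A7 means substitution at a pyranone by the most hindered phenol of ring B.
- Comparison: the chosen route brings the a3 carbon in as the propargylic carbon of the ynol ether and the a4 oxygen as silicon, so the regiochemistry that the alternative leaves to a late electrophilic substitution is decided when the tethers are built.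

Key step: step 19

Assumption: the lactol carbon epimerises in solution through the ring-opened formyl acid, so 32 can be held only as a solid; racemic 31 is assumed to crystallise as a conglomerate, and the first seed crystals of 32 are taken from hand-sorted crystals whose configuration is assigned by anomalous X-ray dispersion.

## Route

Step 1
Reactants: 1 methyl orsellinate (methyl 2,4-dihydroxy-6-methylbenzoate)
Product: 2 methyl 2,4-diacetoxy-6-methylbenzoate
Conditions: Ac2O, pyridine, DMAP (cat.), 0 °C to rt
Reagents that add atoms: acetic anhydride, CC(=O)OC(C)=O
Why: Nucleophile-catalysed O-acetylation of both phenols; the acetates make the ring too electron-poor for electrophilic bromination and leave the aryl methyl group as the only benzylic site for the next step.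

Step 2
Reactants: 2 methyl 2,4-diacetoxy-6-methylbenzoate
Product: 3 methyl 2,4-diacetoxy-6-(dibromomethyl)benzoate
Conditions: NBS (2.3 equiv), AIBN (cat.), PhCF3, reflux, visible light
Reagents that add atoms: N-bromosuccinimide, O=C1CCC(=O)N1Br
Why: Wohl–Ziegler radical bromination; ortho-toluates are known to go to the benzal bromide with two equivalents, and no other C–H bond in 2 is activated towards a bromine atom.

Step 3
Reactants: 3 methyl 2,4-diacetoxy-6-(dibromomethyl)benzoate
Product: 4 methyl 2-(dimethoxymethyl)-4,6-dihydroxybenzoate
Conditions: NaOMe (6 equiv), MeOH, 0 °C to reflux; then TsOH to pH 2, HC(OMe)3, rt; NaHCO3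
Reagents that add atoms: sodium methoxide, [Na+].[O-]C
Why: Methanolysis of a benzal bromide to the dimethyl acetal with concurrent transesterification of both aryl acetates; the dibromomethyl carbon is meta to both phenoxides, so no quinone methide can form, and any lactone-type species arising from participation of the neighbouring ester is reopened by methoxide to the methyl ester. The anhydrous acid and orthoformate stage is a safeguard that returns any free aldehyde to the acetal without water ever meeting the formyl ester.

Step 4
Reactants: 4 methyl 2-(dimethoxymethyl)-4,6-dihydroxybenzoate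
Product: 5 methyl 4-(benzyloxy)-2-(dimethoxymethyl)-6-hydroxybenzoate
Conditions: BnBr (1.05 equiv), K2CO3, acetone, reflux
Reagents that add atoms: benzyl bromide, BrCc1ccccc1
Why: Williamson etherification; the phenol para to the ester is the more acidic and is not hydrogen-bonded, whereas the ortho phenol is chelated to the ester carbonyl and stays free, the usual selectivity of 2,4-dihydroxybenzoates.

Step 5
Reactants: 5 methyl 4-(benzyloxy)-2-(dimethoxymethyl)-6-hydroxybenzoate
Product: 6 methyl 4-(benzyloxy)-6-(dimethoxymethyl)-3-formyl-2-hydroxybenzoate
Conditions: MgCl2, Et3N, (CH2O)n, MeCN, reflux; cold citric acid work-up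
Reagents that add atoms: paraformaldehyde (as formaldehyde), C=O
Why: Casnati–Skattebøl ortho-formylation; formaldehyde is delivered from magnesium to the carbon ortho to the phenoxide, and the only free ortho position of the only free phenol is the future b2, so the regiochemistry is fixed by the mechanism. The conditions are basic and leave the acetal untouched.

Step 6
Reactants: 6 methyl 4-(benzyloxy)-6-(dimethoxymethyl)-3-formyl-2-hydroxybenzoate
Product: 7 methyl 4-(benzyloxy)-6-(dimethoxymethyl)-2-hydroxy-3-(hydroxymethyl)benzoate
Conditions: NaBH4, THF/MeOH, 0 °C
Reagents that add atoms: none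
Why: Borohydride reduction of the aldehyde; the doubly ortho-substituted methyl ester is not reduced under these conditions.

Step 7
Reactants: 7 methyl 4-(benzyloxy)-6-(dimethoxymethyl)-2-hydroxy-3-(hydroxymethyl)benzoate
Product: 8 methyl 5-(benzyloxy)-7-(dimethoxymethyl)-2,2-dimethyl-4H-1,3-benzodioxine-8-carboxylate
Conditions: Me2C(OMe)2, PPTS (cat.), acetone, rt to 40 °C
Reagents that add atoms: 2,2-dimethoxypropane, COC(C)(C)OC
Why: Transketalisation to the isopropylidene ketal of a salicyl alcohol; with the b1 oxygen benzylated only the b3 phenol can close the six-membered ring, and under anhydrous conditions the dimethyl acetal can only exchange with itself.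

Step 8
Reactants: 8 methyl 5-(benzyloxy)-7-(dimethoxymethyl)-2,2-dimethyl-4H-1,3-benzodioxine-8-carboxylate
Product: 9 methyl 7-(dimethoxymethyl)-5-hydroxy-2,2-dimethyl-4H-1,3-benzodioxine-8-carboxylate
Conditions: H2 (1 atm), Pd/C (10 wt% palladium on carbon), EtOAc, rt
Reagents that add atoms: none
Why: Hydrogenolysis of the aryl benzyl ether under neutral conditions; the ring benzylic C–O bonds of the ketal and the acetal are far slower to cleave without acid.

Step 9
Reactants: 9 methyl 7-(dimethoxymethyl)-5-hydroxy-2,2-dimethyl-4H-1,3-benzodioxine-8-carboxylate
Product: 10 methyl 7-(dimethoxymethyl)-6-formyl-5-hydroxy-2,2-dimethyl-4H-1,3-benzodioxine-8-carboxylate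
Conditions: MgCl2, Et3N, (CH2O)n, MeCN, reflux; cold citric acid work-up
Reagents that add atoms: paraformaldehyde (as formaldehyde), C=O
Why: Second Casnati–Skattebøl ortho-formylation; the b1 phenoxide has one open ortho carbon, the future b6, so the last ring position is filled without a regiochemical choice.

Step 10
Reactants: 10 methyl 7-(dimethoxymethyl)-6-formyl-5-hydroxy-2,2-dimethyl-4H-1,3-benzodioxine-8-carboxylate
Product: 11 methyl 5-(allyloxy)-7-(dimethoxymethyl)-6-formyl-2,2-dimethyl-4H-1,3-benzodioxine-8-carboxylate
Conditions: allyl bromide, K2CO3, DMF, rt
Reagents that add atoms: allyl bromide, C=CCBr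
Why: Williamson etherification of the only free phenol; the allyl ether marks the b1 oxygen unambiguously before the b6 oxygen is created, cannot migrate to a neighbouring phenoxide and can later be removed without acid.

Step 11
Reactants: 11 methyl 5-(allyloxy)-7-(dimethoxymethyl)-6-formyl-2,2-dimethyl-4H-1,3-benzodioxine-8-carboxylate
Product: 13 methyl 5-(allyloxy)-7-(dimethoxymethyl)-6-hydroxy-2,2-dimethyl-4H-1,3-benzodioxine-8-carboxylate, via aryl formate 12 (not isolated)
Conditions: mCPBA, Na2HPO4, CH2Cl2, 0 °C to rt; then K2CO3 (cat.), MeOH, 0 °C
Reagents that add atoms: 3-chloroperoxybenzoic acid, OOC(=O)c1cccc(Cl)c1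
Why: Baeyer–Villiger oxidation of an electron-rich benzaldehyde (Dakin-type aryl migration, helped by the ortho and para oxygens), then methanolysis of the aryl formate; the monosubstituted allyl alkene is epoxidised much more slowly and the buffer protects ketal and acetal.

Step 12
Reactants: 14 (tert-butyldimethylsilyloxy)acetaldehyde
Product: 15 tert-butyl[(3,3-dibromoprop-2-en-1-yl)oxy]dimethylsilane
Conditions: CBr4, PPh3, CH2Cl2, 0 °C
Reagents that add atoms: carbon tetrabromide, BrC(Br)(Br)Br
Why: Ramirez dibromo-olefination (first stage of the Corey–Fuchs sequence) of an unhindered aldehyde.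

Step 13
Reactants: 13 methyl 5-(allyloxy)-7-(dimethoxymethyl)-6-hydroxy-2,2-dimethyl-4H-1,3-benzodioxine-8-carboxylate; 15 tert-butyl[(3,3-dibromoprop-2-en-1-yl)oxy]dimethylsilane
Product: 17 methyl 5-(allyloxy)-6-{[3-(tert-butyldimethylsilyloxy)prop-1-yn-1-yl]oxy}-7-(dimethoxymethyl)-2,2-dimethyl-4H-1,3-benzodioxine-8-carboxylate, via Z-bromoenol ether 16 (not isolated)
Conditions: CuI (10 mol%), 2,2′-bipyridine (20 mol%), K3PO4, toluene, 110 °C; then KOt-Bu, THF, 0 °C
Reagents that add atoms: none
Why: Ullmann-type C–O coupling of a phenol with a 1,1-dibromoalkene at monovalent copper, which replaces the bromine trans to the alkyl group, followed by anti E2 dehydrobromination to the ynol ether; both ortho positions of the allyl ether are blocked, so no Claisen product can form, and the hindered methyl ester withstands the bulky alkoxide at 0 °C.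

Step 14
Reactants: 17 methyl 5-(allyloxy)-6-{[3-(tert-butyldimethylsilyloxy)prop-1-yn-1-yl]oxy}-7-(dimethoxymethyl)-2,2-dimethyl-4H-1,3-benzodioxine-8-carboxylate
Product: 18 methyl 6-{[3-(tert-butyldimethylsilyloxy)prop-1-yn-1-yl]oxy}-7-(dimethoxymethyl)-5-hydroxy-2,2-dimethyl-4H-1,3-benzodioxine-8-carboxylate
Conditions: Pd(PPh3)4 (5 mol%), morpholine, THF, rt; used at once
Reagents that add atoms: none
Why: Tsuji–Trost deallylation through an allyl complex of zerovalent palladium with an amine as allyl acceptor; the conditions are neutral, which the acid-sensitive ynol ether requires.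

Step 15
Reactants: 18 methyl 6-{[3-(tert-butyldimethylsilyloxy)prop-1-yn-1-yl]oxy}-7-(dimethoxymethyl)-5-hydroxy-2,2-dimethyl-4H-1,3-benzodioxine-8-carboxylate; 19 but-2-ynoic acid
Product: 21 methyl 5-(but-2-ynoyloxy)-6-{[3-(tert-butyldimethylsilyloxy)prop-1-yn-1-yl]oxy}-7-(dimethoxymethyl)-2,2-dimethyl-4H-1,3-benzodioxine-8-carboxylate, via but-2-ynoic anhydride 20 (not isolated)
Conditions: 19 (2.2 equiv), DCC (1.1 equiv), CH2Cl2, 0 °C; then 18, Et3N, DMAP (cat.), −20 to 0 °C
Reagents that add atoms: none
Why: Steglich-type acylation of the phenol with the preformed symmetric anhydride; preforming the anhydride keeps free carboxylic acid away from the ynol ether, to which acids add, and low temperature limits conjugate addition of DMAP to the ynoate.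

Step 16
Reactants: 21 methyl 5-(but-2-ynoyloxy)-6-{[3-(tert-butyldimethylsilyloxy)prop-1-yn-1-yl]oxy}-7-(dimethoxymethyl)-2,2-dimethyl-4H-1,3-benzodioxine-8-carboxylate
Product: 22 methyl 5-(but-2-ynoyloxy)-7-(dimethoxymethyl)-6-[(3-hydroxyprop-1-yn-1-yl)oxy]-2,2-dimethyl-4H-1,3-benzodioxine-8-carboxylate
Conditions: TBAF/AcOH (1:1), THF, 0 °C
Reagents that add atoms: none
Why: Buffered fluoride desilylation of the only silyl ether in the molecule; the ketal on b2/b3 is inert to fluoride and the aryl ester tolerates the buffered reagent.

Step 17
Reactants: 23 dichlorodimethylsilane; 24 ethynylmagnesium bromide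
Product: 25 chloro(ethynyl)dimethylsilane
Conditions: 23 (3 equiv), THF, −78 °C to rt, slow addition of 24; fractional distillation under N2
Reagents that add atoms: none
Why: Substitution at silicon by an alkynyl Grignard reagent; excess dichlorosilane and inverse addition suppress double substitution.

Step 18
Reactants: 22 methyl 5-(but-2-ynoyloxy)-7-(dimethoxymethyl)-6-[(3-hydroxyprop-1-yn-1-yl)oxy]-2,2-dimethyl-4H-1,3-benzodioxine-8-carboxylate; 25 chloro(ethynyl)dimethylsilane
Product: 26 methyl 5-(but-2-ynoyloxy)-7-(dimethoxymethyl)-6-({3-[(ethynyldimethylsilyl)oxy]prop-1-yn-1-yl}oxy)-2,2-dimethyl-4H-1,3-benzodioxine-8-carboxylate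
Conditions: Et3N, DMAP (cat.), CH2Cl2, 0 °C; filtered through Et3N-deactivated silica and used at once
Reagents that add atoms: none
Why: Silylation of a primary alcohol with a chlorosilane; the hydrolytically labile silyl ether is made last so that it meets only the cyclotrimerisation.

Step 19
Reactants: 26 methyl 5-(but-2-ynoyloxy)-7-(dimethoxymethyl)-6-({3-[(ethynyldimethylsilyl)oxy]prop-1-yn-1-yl}oxy)-2,2-dimethyl-4H-1,3-benzodioxine-8-carboxylate
Product: 27 oxasilole-fused depsidone: ring A with a6 methyl, a5 hydrogen and a 1,1-dimethyl-1,3-dihydro-2,1-benzoxasilole ring across a4 (silicon) and a3 (methylene); ring C closed; ring B with the b2/b3 isopropylidene ketal, b4 methyl ester and b5 dimethyl acetal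
Conditions: RhCl(PPh3)3 (10 mol%), toluene (degassed), 80 °C, 26 added over 6 h to a final 0.005 M
Reagents that add atoms: none
Why: Intramolecular (2+2+2) alkyne cyclotrimerisation, the closest precedent being RhCl(PPh3)3-catalysed cyclisations of tethered triynes that carry temporary silyl ether links. Monovalent rhodium binds the 1,6-diyne made up of the ynol ether and the ethynylsilane and couples them oxidatively to a trivalent rhodacyclopentadiene, which closes the five-membered oxasilole and forms bond a3–a4. The but-2-ynoate held on the neighbouring b1 oxygen then inserts into the Rh–C bond at a2 (bond a1–a2), which is the seven-membered closure of ring C across the ortho-phenylene diether of ring B; reductive elimination forms bond a5–a6, aromatises ring A and returns monovalent rhodium. Ring A thus forms by the cycloaddition itself, ring C by fusion through the aryl ester and aryl ether (seven-membered), and the oxasilole by fusion through the CH2–O–Si link (five-membered). No stereocentre is created. The step needs chemoselectivity for the intramolecular path over oligomerisation through the terminal alkyne, which slow addition into dilute catalyst secures, and it needs the aryl ester to reach its less favoured rotamer, which 80 °C allows. Regiochemistry is not at issue because each alkyne is fixed by its tether: the methyl group ends at a6, silicon at a4 and the oxygenated methylene at a3. The electron-rich ynol ether and the electron-poor ynoate are a matched pair for metallacycle formation and insertion.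

Step 20
Reactants: 27 oxasilole-fused depsidone
Product: 28 protected depsidone with a4 hydroxyl and a3 hydroxymethyl (ring B as in 27)
Conditions: H2O2 (30% aq.), KF, KHCO3, THF/MeOH, rt
Reagents that add atoms: hydrogen peroxide, OO
Why: Tamao–Fleming oxidation of an aryl(alkoxy)silane; the strained oxasilole makes silicon Lewis-acidic, hydroperoxide adds and the aryl group migrates from silicon to oxygen with retention of position, giving the phenol and freeing the a3 alcohol. The ring C carbonyl is shielded by the a6 methyl group and the a2 oxygen, and no aldehyde is present that peroxide could attack.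

Step 21
Reactants: 28 protected depsidone with a4 hydroxyl and a3 hydroxymethyl
Product: 29 protected depsidone with a4 hydroxyl and a3 formyl (ring B as in 27)
Conditions: MnO2 (activated), CH2Cl2, rt
Reagents that add atoms: none
Why: MnO2 oxidation of a benzylic alcohol to the salicylaldehyde; it is the only free alcohol because b2 is still inside the ketal.

Step 22
Reactants: 29 protected depsidone with a4 hydroxyl and a3 formyl
Product: 31 racemic salazinic acid, via formyl methyl ester 30 (not isolated)
Conditions: HCl (2 M aq.), THF, 40 °C; then NaHCO3 (aq) to pH 8, rt; HCl to pH 2, 0 °C, filtration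
Reagents that add atoms: water, O
Why: Acid hydrolysis of the isopropylidene ketal and the dimethyl acetal gives 30; at pH 8 the hydrate anion of the b5 aldehyde attacks the neighbouring methyl ester intramolecularly, the neighbouring-group ester cleavage known for methyl 2-formylbenzoate, which removes the methyl ester without strong hydroxide reaching ring C. Acidification closes ring D as the lactol, which forms without facial control and is therefore racemic.

Step 23
Reactants: 31 racemic salazinic acid
Product: 32 (S)-salazinic acid
Conditions: seed crystals of 32, glass beads, acetone/H2O, NaOAc/AcOH (cat.), 25 °C, stirred slurry; filtration, cold wash, drying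
Reagents that add atoms: none
Why: Proposed new method: the lactol carbon racemises in the liquid phase by acetate-catalysed ring opening to the achiral formyl carboxylic acid, while grinding of a seeded conglomerate slurry lets crystals of the seeded hand grow at the expense of the other (attrition-enhanced deracemisation, Viedma ripening), so the (S) configuration is set by the seed crystals and held by the lattice; the closest known cases are deracemisations of conglomerates that racemise in solution by reversible ring opening or proton transfer, such as isoindolinones and amino acid imines.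

## Compound list

1 | methyl orsellinate (methyl 2,4-dihydroxy-6-methylbenzoate) | COC(=O)c1c(C)cc(O)cc1O | starting material
2 | methyl 2,4-diacetoxy-6-methylbenzoate | COC(=O)c1c(C)cc(OC(C)=O)cc1OC(C)=O | intermediate
3 | methyl 2,4-diacetoxy-6-(dibromomethyl)benzoate | COC(=O)c1c(C(Br)Br)cc(OC(C)=O)cc1OC(C)=O | intermediate
4 | methyl 2-(dimethoxymethyl)-4,6-dihydroxybenzoate | COC(=O)c1c(C(OC)OC)cc(O)cc1O | intermediate
5 | methyl 4-(benzyloxy)-2-(dimethoxymethyl)-6-hydroxybenzoate | COC(=O)c1c(C(OC)OC)cc(OCc2ccccc2)cc1O | intermediate
6 | methyl 4-(benzyloxy)-6-(dimethoxymethyl)-3-formyl-2-hydroxybenzoate | COC(=O)c1c(C(OC)OC)cc(OCc2ccccc2)c(C=O)c1O | intermediate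
7 | methyl 4-(benzyloxy)-6-(dimethoxymethyl)-2-hydroxy-3-(hydroxymethyl)benzoate | COC(=O)c1c(C(OC)OC)cc(OCc2ccccc2)c(CO)c1O | intermediate
8 | methyl 5-(benzyloxy)-7-(dimethoxymethyl)-2,2-dimethyl-4H-1,3-benzodioxine-8-carboxylate | COC(=O)c1c(C(OC)OC)cc(OCc2ccccc2)c2COC(C)(C)Oc12 | intermediate
9 | methyl 7-(dimethoxymethyl)-5-hydroxy-2,2-dimethyl-4H-1,3-benzodioxine-8-carboxylate | COC(=O)c1c(C(OC)OC)cc(O)c2COC(C)(C)Oc12 | intermediate
10 | methyl 7-(dimethoxymethyl)-6-formyl-5-hydroxy-2,2-dimethyl-4H-1,3-benzodioxine-8-carboxylate | COC(=O)c1c(C(OC)OC)c(C=O)c(O)c2COC(C)(C)Oc12 | intermediate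
11 | methyl 5-(allyloxy)-7-(dimethoxymethyl)-6-formyl-2,2-dimethyl-4H-1,3-benzodioxine-8-carboxylate | COC(=O)c1c(C(OC)OC)c(C=O)c(OCC=C)c2COC(C)(C)Oc12 | intermediate
12 | methyl 5-(allyloxy)-7-(dimethoxymethyl)-6-(formyloxy)-2,2-dimethyl-4H-1,3-benzodioxine-8-carboxylate (aryl formate) | COC(=O)c1c(C(OC)OC)c(OC=O)c(OCC=C)c2COC(C)(C)Oc12 | intermediate
13 | methyl 5-(allyloxy)-7-(dimethoxymethyl)-6-hydroxy-2,2-dimethyl-4H-1,3-benzodioxine-8-carboxylate | COC(=O)c1c(C(OC)OC)c(O)c(OCC=C)c2COC(C)(C)Oc12 | intermediate
14 | (tert-butyldimethylsilyloxy)acetaldehyde | O=CCO[Si](C)(C)C(C)(C)C | starting material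
15 | tert-butyl[(3,3-dibromoprop-2-en-1-yl)oxy]dimethylsilane | BrC(Br)=CCO[Si](C)(C)C(C)(C)C | intermediate
16 | methyl 5-(allyloxy)-6-{[(1Z)-1-bromo-3-(tert-butyldimethylsilyloxy)prop-1-en-1-yl]oxy}-7-(dimethoxymethyl)-2,2-dimethyl-4H-1,3-benzodioxine-8-carboxylate | COC(=O)c1c(C(OC)OC)c(O/C(Br)=C/CO[Si](C)(C)C(C)(C)C)c(OCC=C)c2COC(C)(C)Oc12 | intermediate
17 | methyl 5-(allyloxy)-6-{[3-(tert-butyldimethylsilyloxy)prop-1-yn-1-yl]oxy}-7-(dimethoxymethyl)-2,2-dimethyl-4H-1,3-benzodioxine-8-carboxylate | COC(=O)c1c(C(OC)OC)c(OC#CCO[Si](C)(C)C(C)(C)C)c(OCC=C)c2COC(C)(C)Oc12 | intermediate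
18 | methyl 6-{[3-(tert-butyldimethylsilyloxy)prop-1-yn-1-yl]oxy}-7-(dimethoxymethyl)-5-hydroxy-2,2-dimethyl-4H-1,3-benzodioxine-8-carboxylate | COC(=O)c1c(C(OC)OC)c(OC#CCO[Si](C)(C)C(C)(C)C)c(O)c2COC(C)(C)Oc12 | intermediate
19 | but-2-ynoic acid | CC#CC(=O)O | starting material
20 | but-2-ynoic anhydride | CC#CC(=O)OC(=O)C#CC | intermediate
21 | methyl 5-(but-2-ynoyloxy)-6-{[3-(tert-butyldimethylsilyloxy)prop-1-yn-1-yl]oxy}-7-(dimethoxymethyl)-2,2-dimethyl-4H-1,3-benzodioxine-8-carboxylate | COC(=O)c1c(C(OC)OC)c(OC#CCO[Si](C)(C)C(C)(C)C)c(OC(=O)C#CC)c2COC(C)(C)Oc12 | intermediate
22 | methyl 5-(but-2-ynoyloxy)-7-(dimethoxymethyl)-6-[(3-hydroxyprop-1-yn-1-yl)oxy]-2,2-dimethyl-4H-1,3-benzodioxine-8-carboxylate | COC(=O)c1c(C(OC)OC)c(OC#CCO)c(OC(=O)C#CC)c2COC(C)(C)Oc12 | intermediate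
23 | dichlorodimethylsilane | C[Si](C)(Cl)Cl | starting material
24 | ethynylmagnesium bromide | C#C[Mg]Br | starting material
25 | chloro(ethynyl)dimethylsilane | C#C[Si](C)(C)Cl | intermediate
26 | methyl 5-(but-2-ynoyloxy)-7-(dimethoxymethyl)-6-({3-[(ethynyldimethylsilyl)oxy]prop-1-yn-1-yl}oxy)-2,2-dimethyl-4H-1,3-benzodioxine-8-carboxylate (triyne) | COC(=O)c1c(C(OC)OC)c(OC#CCO[Si](C)(C)C#C)c(OC(=O)C#CC)c2COC(C)(C)Oc12 | intermediate
27 | oxasilole-fused depsidone (a4 silicon, a3 methylene in a 1,1-dimethyl-1,3-dihydro-2,1-benzoxasilole; a6 methyl; ring B with b2/b3 isopropylidene ketal, b4 methyl ester, b5 dimethyl acetal) | Cc1cc2c(c3c1C(=O)Oc1c4COC(C)(C)Oc4c(C(=O)OC)c(C(OC)OC)c1O3)CO[Si]2(C)C | intermediate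
28 | protected depsidone, a4 hydroxyl, a3 hydroxymethyl (ring B as in 27) | Cc1cc(O)c(CO)c2c1C(=O)Oc1c3COC(C)(C)Oc3c(C(=O)OC)c(C(OC)OC)c1O2 | intermediate
29 | protected depsidone, a4 hydroxyl, a3 formyl (ring B as in 27) | Cc1cc(O)c(C=O)c2c1C(=O)Oc1c3COC(C)(C)Oc3c(C(=O)OC)c(C(OC)OC)c1O2 | intermediate
30 | depsidone with a3 formyl, a4 hydroxyl, b2 hydroxymethyl, b3 hydroxyl, b4 methyl ester, b5 formyl | Cc1cc(O)c(C=O)c2c1C(=O)Oc1c(CO)c(O)c(C(=O)OC)c(C=O)c1O2 | intermediate
31 | racemic salazinic acid | Cc1cc(O)c(C=O)c2c1C(=O)Oc1c(CO)c(O)c3c(c1O2)C(O)OC3=O | intermediate
32 | (S)-salazinic acid | Cc1cc(O)c(C=O)c2c1C(=O)Oc1c(CO)c(O)c3c(c1O2)[C@@H](O)OC3=O | target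

## Step count and least certain steps

Total: 23 steps. Longest linear sequence: 21 steps (steps 1 to 11, 13 to 16 and 18 to 23); steps 12 and 17 are one-step side branches.

**Step 23 (proposed new method).** The racemate may crystallise as a racemic compound and not as a conglomerate, in which case grinding enriches nothing. Racemisation in the slurry may also be too slow to feed the growing crystals. Fallback from 31 to 32 by known means: preparative chromatography of 31 on a polysaccharide chiral stationary phase with an aprotic eluent at low temperature, immediate cold evaporation of the (S) fraction and storage as a solid; the other fraction racemises on standing in solution and is recycled. This fallback makes no new compound (F0).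

**Step 19 (key step).** Three processes may compete: oligomerisation through the terminal alkyne, failure of the seven-membered insertion because the aryl ester prefers the rotamer that turns the ynoate away from the metallacycle, and thermal or metal-induced loss of the ynol ether. The fallback replaces the intramolecular ester partner by a bimolecular one and closes ring C afterwards by lactonisation. It sets out from 17 and returns at 27:
- Fluoride removes the silyl group from 17 to give the propargylic alcohol F1, which is silylated with 25 to the silicon-tethered diyne F2, the b1 oxygen still being allylated.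
- Allyl but-2-ynoate F3 is made from 19 and allyl alcohol.
- Cross-cyclotrimerisation of F2 with excess F3 under RhCl(PPh3)3 gives the diaryl ether F4. The two orientations of the incoming alkyne are no longer fixed by a tether, so an isomer may have to be removed here.
- Pd(PPh3)4 with morpholine removes both allyl groups to give the hydroxy acid F5.
- DCC/DMAP lactonisation, the classical depsidone closure, gives 27.

**Step 13.** The phenol of 13 is flanked on both sides, so the copper-catalysed C–O coupling may be slow, and prolonged heating with base invites isomerisation of the allyl ether. The fallback sets out from 13 and returns at 17: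
- 13 is treated with trichloroethylene and K2CO3 in DMF to give the (E)-1,2-dichlorovinyl ether F6.
- n-BuLi (2 equiv) at −78 °C converts F6 by elimination and chlorine–lithium exchange into the lithium aryloxyacetylide F7.
- Paraformaldehyde gives the lithium alkoxide F8, and TBSCl added to the same flask gives 17.
- The weak point is the organolithium next to the methyl ester, which relies on the two ortho substituents of that ester and on the low temperature.

**Step 20.** The aryl–silicon bond is para to the ester carbonyl and may undergo protodesilylation under fluoride instead of oxidative migration; hydroperoxide may also open ring C. The fallback sets out from 27 and returns at 28: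
- Ipso-iododesilylation of 27 with ICl buffered by K2CO3, then aqueous work-up, gives the aryl iodide F9 with the a3 alcohol free.
- F9 is then hydroxylated with benzaldoxime as hydroxide surrogate, Cs2CO3 and a zerovalent palladium catalyst (Pd2(dba)3 with a bulky biarylphosphine), which gives 28 without any peroxide.

**Step 22.** The intramolecular cleavage of the b4 methyl ester may be incomplete, ring C may open during the bicarbonate stage, or the b2 benzylic alcohol may be substituted in the acid stage. Fallback from 29 to 31: LiI in pyridine at reflux demethylates the b4 ester by SN2 attack at the methyl carbon, a mode that cannot touch an aryl ester, and gives the carboxylic acid F10; aqueous HCl in THF then removes ketal and acetal and the acid closes directly onto the aldehyde to give 31.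

**Step 5 (step 9 uses the same reaction).** The formylation has to occur at a carbon flanked by the magnesium phenoxide and the benzyl ether and may stall, or the acetal may be lost on work-up. Fallback from 5 to 7: boronate-directed ortho-hydroxymethylation with PhB(OH)2, paraformaldehyde and catalytic propionic acid in toluene at reflux gives the benzodioxaborin F11, and exchange with propane-1,3-diol releases 7 directly, bypassing 6.

## Further compounds

F0 | step 23 | none | none
F1 | step 19 | methyl 5-(allyloxy)-7-(dimethoxymethyl)-6-[(3-hydroxyprop-1-yn-1-yl)oxy]-2,2-dimethyl-4H-1,3-benzodioxine-8-carboxylate | COC(=O)c1c(C(OC)OC)c(OC#CCO)c(OCC=C)c2COC(C)(C)Oc12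
F2 | step 19 | methyl 5-(allyloxy)-7-(dimethoxymethyl)-6-({3-[(ethynyldimethylsilyl)oxy]prop-1-yn-1-yl}oxy)-2,2-dimethyl-4H-1,3-benzodioxine-8-carboxylate | COC(=O)c1c(C(OC)OC)c(OC#CCO[Si](C)(C)C#C)c(OCC=C)c2COC(C)(C)Oc12
F3 | step 19 | allyl but-2-ynoate | CC#CC(=O)OCC=C
F4 | step 19 | oxasilole-fused diaryl ether with a1 allyl ester and b1 allyl ether (ring C open) | Cc1cc2c(c(Oc3c(OCC=C)c4COC(C)(C)Oc4c(C(=O)OC)c3C(OC)OC)c1C(=O)OCC=C)CO[Si]2(C)C
F5 | step 19 | oxasilole-fused diaryl ether with a1 carboxylic acid and b1 hydroxyl | Cc1cc2c(c(Oc3c(O)c4COC(C)(C)Oc4c(C(=O)OC)c3C(OC)OC)c1C(=O)O)CO[Si]2(C)C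
F6 | step 13 | methyl 5-(allyloxy)-6-{[(E)-1,2-dichloroethenyl]oxy}-7-(dimethoxymethyl)-2,2-dimethyl-4H-1,3-benzodioxine-8-carboxylate | COC(=O)c1c(C(OC)OC)c(O/C(Cl)=C\Cl)c(OCC=C)c2COC(C)(C)Oc12
F7 | step 13 | lithium aryloxyacetylide of ring B (b1 allyl ether) | COC(=O)c1c(C(OC)OC)c(OC#C[Li])c(OCC=C)c2COC(C)(C)Oc12
F8 | step 13 | lithium alkoxide of the propargylic alcohol (b1 allyl ether) | COC(=O)c1c(C(OC)OC)c(OC#CCO[Li])c(OCC=C)c2COC(C)(C)Oc12
F9 | step 20 | protected depsidone with a4 iodide and a3 hydroxymethyl | Cc1cc(I)c(CO)c2c1C(=O)Oc1c3COC(C)(C)Oc3c(C(=O)OC)c(C(OC)OC)c1O2
F10 | step 22 | protected depsidone with a3 formyl, a4 hydroxyl and free b4 carboxylic acid | Cc1cc(O)c(C=O)c2c1C(=O)Oc1c3COC(C)(C)Oc3c(C(=O)O)c(C(OC)OC)c1O2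
F11 | step 5 | methyl 5-(benzyloxy)-7-(dimethoxymethyl)-2-phenyl-4H-1,3,2-benzodioxaborinine-8-carboxylate | COC(=O)c1c(C(OC)OC)cc(OCc2ccccc2)c2COB(c3ccccc3)Oc12
A1 | alternative 1 | methyl acetoacetate | COC(=O)CC(C)=O
A2 | alternative 1 | methyl 2-(aryloxy)-3,4,4-trimethoxybut-2-enoate carrying ring A on the a2 oxygen | COC(=O)C(Oc1cc(OCOC)cc(C)c1C(=O)OC(C)(C)C)=C(OC)C(OC)OC
A3 | alternative 1 | diaryl ether with new ring B as a resorcinol (b1 and b3 hydroxyl, b4 methyl ester, b5 dimethyl acetal, b2 hydrogen) | COC(=O)c1c(O)cc(O)c(Oc2cc(OCOC)cc(C)c2C(=O)OC(C)(C)C)c1C(OC)OC
A4 | alternative 2 | isocoumarin-fused protected depsidone | Cc1cc(OCOC)c(C=O)c2c1C(=O)Oc1c(CO[Si](C)(C)C(C)(C)C)c(OCOC)c3c(c1O2)C=COC3=O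
A5 | alternative 2 | protected salazinic acid lactol | Cc1cc(OCOC)c(C=O)c2c1C(=O)Oc1c(CO[Si](C)(C)C(C)(C)C)c(OCOC)c3c(c1O2)[C@@H](O)OC3=O
A6 | alternative 3 | dehydroacetic acid | CC(=O)C1=C(O)C=C(C)OC1=O
A7 | alternative 3 | 3-acetyl-6-methyl-4-(aryloxy)pyran-2-one carrying ring B through the b6 oxygen, b1 hydroxyl free | CC(=O)C1=C(Oc2c(O)c(CO[Si](C)(C)C(C)(C)C)c(OCOC)c(C(=O)OC)c2C(OC)OC)C=C(C)OC1=O
A8 | alternative 3 | protected depsidone lacking the a3 formyl group | Cc1cc(O)cc2c1C(=O)Oc1c(CO[Si](C)(C)C(C)(C)C)c(OCOC)c(C(=O)OC)c(C(OC)OC)c1O2
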